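The nucleophile offers the set-free acid a far stronger home than the free base does: in the noon flask, multiplying each binding constant by the amount on hand, nucleophile at the start and free base at saturation, gives 500 against 2.60. So I follow one ratio of two rates, in which time drops out.

| flask | electrophile | nucleophile | gas | time |
|---|---|---|---|---|
| dawn | 0.012 M | 0.0240 M | 3.2 mM (held) | 2.5 min |
| noon | 0.012 M | 0.0120 M | 3.2 mM (held) | 2.5 min |
| summer | 0.012 M | 0.0480 M | 3.2 mM (held) | 2.5 min |

    electrophile + nucleophile → acid set free + target (k1 = 0.482 M⁻¹ s⁻¹)
    nucleophile + acid set free ⇌ protonated nucleophile, settled at all times (K2 = 42000 M⁻¹)
    acid set free + free base ⇌ salt of the base (K3 = 813 M⁻¹, k3 = 2.42 M⁻¹ s⁻¹)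
    target → over-reaction product (k4 = 0.00199 s⁻¹)
    electrophile + target ⇌ idle adduct, settled at all times (K5 = 304 M⁻¹)
    gas ⇌ free base, rate k6*(csat - [free base]) (k6 = 0.129 s⁻¹, csat = 3.2 mM)

- part of the electrophile that has reacted at the end, dawn
- part of the electrophile that has reacted at the end, noon
- part of the electrophile that has reacted at the end, summer
- what raising the concentration of nucleophile from its lowest to its highest value here does to the part of the electrophile that has reacted (changes below 5 percentage points count as none) (it falls / no change / it rises)

- in percentages every species weighs as the electrophile in it: one idle adduct counts as two
- for target the idle adduct is counted in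
- at the start none of free base is dissolved
- in an amount of target, one idle adduct counts as one target
- what has gone from electrophile into another species counts as reacted, even if it can come back
- run time (dawn): 2.5 min

I want the free nucleophile lost per electrophile that passes through the forming step. One nucleophile is consumed in that step, and a second may take the acid. I reckon this two ways for noon, at the moment when half its nucleophile, 0.00600 M, is free. The free base is dissolved early, since its transfer time of 7.75 s is far shorter than the run.

By balance, the acid's share on the nucleophile gives 1.99. By rates, protonated nucleophile is then half the free nucleophile, so the acid set free stands near 1.19 × 10⁻⁵ M. Salt formation then runs at 0.00354 of the forming rate, which gives 2.00.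

The two part in the third digit, and the balance way is the one that cheats. It supposes salt at its balance of 3.10 × 10⁻⁵ M, while the rate delivers about 1.38 × 10⁻⁵ M in the run. So I carry the second figure as the nucleophile price, π.

With π known, the noon nucleophile reaches 50.1 % of the electrophile, so the nucleophile is the limiting reagent there. At noon, unturned electrophile over free nucleophile grows from 1 to E = 2.38, which gives a turnover of 36.7 % of the charge. The adduct balance takes a further 22.1 % of the electrophile out of the free pool, so my noon figure is 58.8 %. I read it as high, because my rate counts the adduct's share as free electrophile, and that share is 0.602 of my turnover. The summer charge reaches further than the noon charge, so I expect the part reacted to rise.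

The forecast gives 76 % for dawn, 53 % for noon and 89.5 % for summer, with the verdict it rises, and its noon value sits below my noon figure. Its grounds are that “each electrophile effectively costs two nucleophiles”.

The flask gives 76.3 % for dawn, 53.4 % for noon and 90.6 % for summer, and with more nucleophile the verdict is it rises, by 37 percentage points from noon to summer. At noon, target and over-reaction product together hold 33.5 % of the electrophile, against my turnover of 36.7 %. Now take the dawn flask charged with 0.0060 M of nucleophile instead. Its target and over-reaction product at π = 2.00 leave 25.1 % of its nucleophile free, and that flask holds 26 %.

Its constants are those of an exercise; the run is a simulation.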